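Readings and results are simulated from invented constants.

J is charged at 43 mM, less than the 64.5 mM of E, so, reckoned one to one, J is the limiting reagent and the ledger is kept in J.

in all of them: Q 12 µM

|  | J | E | remark | time |
|---|---|---|---|---|
| dawn | 43 mM | 64.5 mM | run made earlier |  |
| spring | 64 mM | 64.5 mM | run made earlier |  |
| ochre | 43 mM | 64.5 mM | everything together at the start | 4.0 d |
| teal | 43 mM (fed, over 3.0 d) | 64.5 mM | all else is in the flask from the start; the feed brings no volume worth counting | 4.0 d |
| green | 43 mM | 64.5 mM (fed, over 3.0 d) | all else is in the flask from the start; the feed brings no volume worth counting | 4.0 d |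

dawn run (percent of the J charged)

| time / d | D / % |
|---|---|
| 0.208 | 4.2 |
| 0.333 | 4.5 |
| 0.500 | 8.7 |
| 0.833 | 13.8 |
| 1.67 | 25.5 |
| 2.50 | 34.5 |

spring run (percent of the J charged)

| time / h | D / % |
|---|---|
| 2.00 | 1.6 |
| 6.00 | 4.5 |
| 10.0 | 5.8 |
| 15.0 | 9.4 |
| 20.0 | 12.4 |
| 30.0 | 16.8 |

(scatter of a reading: 0.5 percentage points)

1. the flask with the highest amount of D, in percent of the J charged ("all alike" if they lie within 1.5 percentage points) (ochre / teal / green / all alike)
2. final D, as a percentage of the J charged, in ochre
3. final D, as a percentage of the J charged, in teal
4. final D, as a percentage of the J charged, in green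

- the numbers in the tables scatter with a standard deviation of 0.5 percentage points

The first entry is small: Q at 12 µM can hold at most 0.0279% of the charge, so each mole of J is booked as free J or as D.

Dawn has ochre's recipe, so its readings give the split. With E frozen at its charge, free J decays as a pseudo-first-order lag. The last reading, 34.5% at 2.50 d, gives a rate of 0.169 d⁻¹, a time constant of 5.91 d. The dawn reading at 0.833 d gives 0.178 d⁻¹, close by. Spring, with 64 mM of J, reads a slower 0.147 d⁻¹, so the frozen constant is an approximation. Over 4.0 d, ochre's ledger books 49.2% as D and the rest as free J.

A steady feed delivers its dose on average half way through the feed. In teal the mean portion of J therefore reacts for less than the run time. In green the E fed in up to each moment, summed over the run as a share of its charge and with its consumption set aside, comes to the same shortened time. Both fed flasks are thus booked with the run time less half the feed time, 2.50 d: the working time. It matches the time of dawn's last reading, so teal and green each book 34.5% as D, and ochre leads.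

The forecast names ochre, with 47.5% for ochre, 36% for teal and 34.5% for green, on the ground “Feeding loses reaction time, so ochre wins.” It parts from this ledger on ochre, lower, and on teal, higher.

Ochre gives the most D: 47.7%, with free J at 52.3%. Teal gives 35.0% and green 34.6%.

    E + G ⇌ X (K = 16.1 M⁻¹, k = 1.98 × 10⁵ M⁻¹ h⁻¹)
    X → Q + D (k = 159 h⁻¹)
    2 Q ⇌ L, settled at all times (K = 1.40 × 10⁵ M⁻¹)
    J + Q ⇌ G (K = 12.2 M⁻¹, k = 1.42 × 10⁶ M⁻¹ h⁻¹)

Against the 34.5% booked at the working time of 2.50 d, teal stands 0.50 points above and green 0.10 points above, while ochre stands 1.5 points under its own ledger figure. For green with 160 mM of E, the working time over a time constant divided by the ratio of E charges gives 65.0%, and that flask stands at 65.0%. In green itself, by 2.00 d, with E still coming in and standing at 59.0% of its own charge, D had reached 11.5%, and the step of X to Q + D had 33% of its turnover up to 4.0 d behind it. After the feed ended at 3.00 d with D at 23.2%, that step ran on while E went from 84.5% to 76.9% of its charge and brought green's D to 34.6% at 4.00 d.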